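**Plan**

1. Numbering: C1 is the lactone carbonyl and the chain runs to C16, the CH bonded to phenyl; the O–O bridge joins C3 and C6.
2. Cuts, in retrosynthetic order: C5–H back to C5–I; the lactone O–C4 bond (γ-lactone ring) back to a 3,6-dihydro-1,2-dioxine acid; both peroxide C–O bonds (at C3 and C6) back to O2 and a (3E,5E)-diene; C4–C5 between two alkenyl units; C11=C12 to an aldehyde and a sulfone.
3. Forward: the chain is joined first (C11=C12 by Julia–Kocienski olefination, C4–C5 by methylalumination/Negishi coupling); the dioxine ring then arises by (4+2) addition of singlet oxygen, the lactone ring by iodolactonisation, and iodine is removed last.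
4. Enabling feature: the lactone oxygen stands on the methyl-bearing ring carbon C4, next to C3, whose CH2–C1 arm lies on the same face of the 1,2-dioxane. That is the imprint of a C3-tethered carboxylate closing on C4 of a ring C4=C5 alkene.
5. Stereochemistry: C8 comes from (R)-citronellal; C3/C6 cis comes from suprafacial O2 addition to the E,E-diene, and the ring configuration that matches C8 is picked by hydrolase resolution; C4 is relayed from C3 by the tether; alkene geometries come from Johnson–Claisen, Julia–Kocienski, syn-carbometalation and syn-hydrozirconation.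

Key step: step 15

Assumption: which of the two cis-dioxine esters a hydrolase turns over first cannot be predicted, so step 14 assumes that an enzyme screen provides one preferring the (3S,6R) ester; with the opposite preference the wanted ester would be the one left over, to be recovered and hydrolysed by itself.

**Sulfone fragment (C12–C16)**

Step 1
Reactants: 1 1-phenylprop-2-en-1-ol (racemic)
Product: 3 ethyl (4E)-5-phenylpent-4-enoate, via mixed ketene acetal 2 (not isolated)
Conditions: MeC(OEt)3 (6 equiv), EtCO2H (0.1 equiv), 140 °C, EtOH distilled off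
Reagents that add atoms: triethyl orthoacetate, CC(OCC)(OCC)OCC
Why: Johnson–Claisen rearrangement through a chair with phenyl equatorial, so the new C15=C16 alkene should be E and conjugated with the arene.

Step 2
Reactants: 3 ethyl (4E)-5-phenylpent-4-enoate
Product: 4 (4E)-5-phenylpent-4-en-1-ol
Conditions: LiAlH4, Et2O, 0 °C; aqueous NaOH work-up
Reagents that add atoms: none
Why: Hydride reduction of an ester to the primary alcohol; the unactivated styrenyl alkene is not touched.

Step 3
Reactants: 4 (4E)-5-phenylpent-4-en-1-ol
Product: 5 1-phenyl-5-{[(4E)-5-phenylpent-4-en-1-yl]sulfanyl}-1H-tetrazole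
Conditions: 1-phenyl-1H-tetrazole-5-thiol, PPh3, DIAD, THF, 0 °C to rt
Reagents that add atoms: 1-phenyl-1H-tetrazole-5-thiol, Sc1nnnn1-c1ccccc1
Why: Mitsunobu thioetherification of an unhindered primary alcohol with an acidic heteroaryl thiol.

Step 4
Reactants: 5 1-phenyl-5-{[(4E)-5-phenylpent-4-en-1-yl]sulfanyl}-1H-tetrazole
Product: 7 1-phenyl-5-{[(4E)-5-phenylpent-4-en-1-yl]sulfonyl}-1H-tetrazole, via sulfoxide 6 (not isolated)
Conditions: 30% H2O2, (NH4)6Mo7O24·4H2O (cat.), EtOH, 0 °C to rt
Reagents that add atoms: hydrogen peroxide, OO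
Why: Molybdate-catalysed sulfide-to-sulfone oxidation, which is routinely selective for sulfur over a conjugated disubstituted alkene.

**Alkynal fragment (C5–C11)**

Step 5
Reactants: 8 (R)-citronellal
Product: 9 (4R)-4,8-dimethylnon-7-en-1-yne
Conditions: dimethyl (1-diazo-2-oxopropyl)phosphonate, K2CO3, MeOH, 0 °C to rt
Reagents that add atoms: dimethyl (1-diazo-2-oxopropyl)phosphonate, CC(=O)C(=[N+]=[N-])P(=O)(OC)OC
Why: Ohira–Bestmann one-carbon homologation of the aldehyde to the terminal alkyne; the stereocentre is β to the carbonyl and cannot epimerise.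

Step 6
Reactants: 9 (4R)-4,8-dimethylnon-7-en-1-yne
Product: 11 (4R)-4-methylhept-6-ynal, via ozonide 10 (not isolated)
Conditions: O3, CH2Cl2, −78 °C, Sudan Red 7B end-point; then PPh3, −78 °C to rt
Reagents that add atoms: ozone, [O-][O+]=O
Why: Chemoselective ozonolysis, since the electron-rich trisubstituted alkene reacts far faster than a terminal alkyne and the dye marks the end-point; reductive work-up gives the aldehyde.

Step 7
Reactants: 7 1-phenyl-5-{[(4E)-5-phenylpent-4-en-1-yl]sulfonyl}-1H-tetrazole; 11 (4R)-4-methylhept-6-ynal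
Product: 13 [(1E,5E,9R)-9-methyldodeca-1,5-dien-11-yn-1-yl]benzene, via potassium sulfonyl carbanion 12 (not isolated)
Conditions: 7, KN(SiMe3)2, DME, −60 °C; then 11, −60 °C to rt
Reagents that add atoms: none
Why: Julia–Kocienski olefination; a 1-phenyltetrazolyl sulfone with a potassium counter-ion in DME should give the E alkene at C11=C12 from two unbranched partners, and the alkyne C–H is too weakly acidic to quench the carbanion.

**Iodoester fragment (C1–C4)**

Step 8
Reactants: 14 pent-3-yn-1-ol
Product: 15 tert-butyl(dimethyl)(pent-3-yn-1-yloxy)silane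
Conditions: TBSCl, imidazole, CH2Cl2, 0 °C to rt
Reagents that add atoms: tert-butyl(chloro)dimethylsilane, CC(C)(C)[Si](C)(C)Cl
Why: Standard silylation; the bulky silyl ether keeps oxygen from coordinating zirconium, so sterics alone steer step 9.

Step 9
Reactants: 15 tert-butyl(dimethyl)(pent-3-yn-1-yloxy)silane
Product: 17 tert-butyl{[(3E)-4-iodopent-3-en-1-yl]oxy}dimethylsilane, via alkenylzirconocene 16 (not isolated)
Conditions: Cp2Zr(H)Cl (1.6 equiv), THF, 50 °C; then I2, THF, 0 °C
Reagents that add atoms: iodine, II
Why: Syn-hydrozirconation of the internal alkyne, equilibrated by excess Zr–H so that zirconium sits on the methyl-bearing carbon, followed by iodinolysis with retention, which gives the E alkenyl iodide.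

Step 10
Reactants: 17 tert-butyl{[(3E)-4-iodopent-3-en-1-yl]oxy}dimethylsilane
Product: 19 (3E)-4-iodopent-3-enoic acid, via (3E)-4-iodopent-3-en-1-ol 18 (not isolated)
Conditions: CrO3, H2SO4, H2O, acetone, 0 °C
Reagents that add atoms: water, O
Why: Jones oxidation, in which the aqueous acid removes the primary silyl ether and H2CrO4 takes the alcohol through the aldehyde hydrate to the acid; the alkenyl iodide and the β,γ-alkene are stable to the cold oxidant.

Step 11
Reactants: 19 (3E)-4-iodopent-3-enoic acid
Product: 20 methyl (3E)-4-iodopent-3-enoate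
Conditions: Me3SiCHN2, toluene/MeOH, 0 °C
Reagents that add atoms: (trimethylsilyl)diazomethane, C[Si](C)(C)C=[N+]=[N-]
Why: Base-free methyl esterification, so the β,γ-double bond cannot slip into conjugation.

**Union and endgame**

Step 12
Reactants: 13 [(1E,5E,9R)-9-methyldodeca-1,5-dien-11-yn-1-yl]benzene; 20 methyl (3E)-4-iodopent-3-enoate
Product: 22 methyl (3E,5E,8R,11E,15E)-4,6,8-trimethyl-16-phenylhexadeca-3,5,11,15-tetraenoate, via alkenylalane 21 (not isolated)
Conditions: 13, AlMe3 (2.5 equiv), Cp2ZrCl2 (0.25 equiv), CH2Cl2, 0 °C to rt; volatiles removed in vacuo; then 20, ZnCl2 (0.3 equiv), Pd(PPh3)4 (5 mol %), THF, rt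
Reagents that add atoms: trimethylaluminium, C[Al](C)C
Why: Zirconium-catalysed methylalumination of the terminal alkyne is syn and puts methyl on C6 and aluminium on C5 (the 1,2-disubstituted alkenes are inert to it), and the Negishi coupling that follows, run with zerovalent palladium and ZnCl2 as transmetalation shuttle, joins C5 to C4 with retention at both alkenyl carbons under neutral conditions, so the diene should be 3E,5E and stay out of conjugation with the ester.

Step 13
Reactants: 22 methyl (3E,5E,8R,11E,15E)-4,6,8-trimethyl-16-phenylhexadeca-3,5,11,15-tetraenoate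
Product: 23 methyl 2-[(3S,6R)-4,6-dimethyl-6-[(2R,5E,9E)-2-methyl-10-phenyldeca-5,9-dien-1-yl]-3,6-dihydro-1,2-dioxin-3-yl]acetate
Conditions: O2, visible light, tetraphenylporphyrin (cat.), CH2Cl2, −20 °C; ene hydroperoxides removed on silica; the two cis adducts are not separated here
Reagents that add atoms: dioxygen, O=O
Why: Photosensitised (4+2) cycloaddition of singlet oxygen to the s-cis diene (made accessible because the C4 methyl clashes with the C6 methyl in the s-trans form) is suprafacial, so the 3E,5E geometry places the C3 arm and the C6 side chain cis; the remote C8 centre cannot bias the diene face, so 23 should be accompanied by a similar amount of its (3R,6S) ring epimer, which is carried on unseparated and removed in step 14, while the ester-flanked C2–H bonds, the C11=C12 alkene and the styrene are poor partners for the competing ene reaction.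

Step 14
Reactants: 23 methyl 2-[(3S,6R)-4,6-dimethyl-6-[(2R,5E,9E)-2-methyl-10-phenyldeca-5,9-dien-1-yl]-3,6-dihydro-1,2-dioxin-3-yl]acetate
Product: 24 2-[(3S,6R)-4,6-dimethyl-6-[(2R,5E,9E)-2-methyl-10-phenyldeca-5,9-dien-1-yl]-3,6-dihydro-1,2-dioxin-3-yl]acetic acid
Conditions: feed is 23 as the unseparated mixture with its (3R,6S) epimer from step 13; Burkholderia cepacia lipase, 0.1 M phosphate buffer pH 7.2/acetone (9:1), 30 °C, pH-stat, stopped before half conversion; acid separated from the unreacted (3R,6S) ester on silica
Reagents that add atoms: water, O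
Why: Lipase-catalysed kinetic resolution by ester hydrolysis, in which the enzyme discriminates the stereocentre β to the acyl carbon (here two diastereomers differing only in ring configuration), run at neutral pH so that the dioxine, whose C3–H is prone to base-induced Kornblum–DeLaMare opening, survives.

Step 15
Reactants: 24 2-[(3S,6R)-4,6-dimethyl-6-[(2R,5E,9E)-2-methyl-10-phenyldeca-5,9-dien-1-yl]-3,6-dihydro-1,2-dioxin-3-yl]acetic acid
Product: 25 (3R,4S,4aR,7aS)-4-iodo-3,4a-dimethyl-3-[(2R,5E,9E)-2-methyl-10-phenyldeca-5,9-dien-1-yl]-4,4a,7,7a-tetrahydro-3H-furo[3,2-c][1,2]dioxin-6-one (cis-fused; iodine on C5 trans to the lactone oxygen on C4)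
Conditions: I2 (3 equiv), NaHCO3 (4 equiv), MeCN, 0 °C, dark; aq Na2S2O3 quench
Reagents that add atoms: iodine, II
Why: Iodine forms an iodonium ion reversibly on the trisubstituted ring alkene C4=C5, on the face opposite the C3 acetic acid arm, and the carboxylate opens it at the more substituted carbon C4 with anti addition, making the O–C4 bond and leaving iodine on C5. The closest known reaction type is the kinetic iodolactonisation of γ,δ-unsaturated acids. The γ-lactone ring closes in the 5-exo mode, and because the nucleophile hangs from the neighbouring ring carbon it can only give the cis-fused bicycle. The new quaternary centre C4 is therefore set by C3 through the tether, and C5 by the anti opening (a centre erased in step 16). The step needs site selectivity among four alkenes and Markovnikov regioselectivity: only C4=C5 has a nucleophile within reach and it is the most substituted alkene, iodonium formation at C11=C12 and at the styrene is reversible and unproductive, and attack at C5 would need a bridged 6-endo closure at the less substituted carbon. The dialkyl peroxide is not expected to react with iodine or iodide under these cold, neutral, dark conditions.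

Step 16
Reactants: 25 (3R,4S,4aR,7aS)-4-iodo-3,4a-dimethyl-3-[(2R,5E,9E)-2-methyl-10-phenyldeca-5,9-dien-1-yl]-4,4a,7,7a-tetrahydro-3H-furo[3,2-c][1,2]dioxin-6-one
Product: 26 (3R,4aS,7aS)-3,4a-dimethyl-3-[(2R,5E,9E)-2-methyl-10-phenyldeca-5,9-dien-1-yl]-4,4a,7,7a-tetrahydro-3H-furo[3,2-c][1,2]dioxin-6-one (the target)
Conditions: Bu3SnH (1.5 equiv, at least 0.3 M), Et3B (0.2 equiv), air, toluene, −20 to 0 °C; aq KF work-up
Reagents that add atoms: none
Why: Radical chain dehalogenation in which the C5 radical must take hydrogen before it attacks O1 and cleaves the O–O bond to an epoxide; concentrated Bu3SnH, a several-fold faster hydrogen donor than (Me3Si)3SiH, low temperature, and the poor overlap of the C5 radical orbital with the ring O–O bond should all favour reduction, and C5 becomes a CH2 so no stereocentre is at stake.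

**Compound list**

1 | 1-phenylprop-2-en-1-ol (racemic) | C=CC(O)c1ccccc1 | starting material
2 | 1-ethoxy-1-[(1-phenylprop-2-en-1-yl)oxy]ethene (mixed ketene acetal) | C=C(OCC)OC(C=C)c1ccccc1 | intermediate (not isolated)
3 | ethyl (4E)-5-phenylpent-4-enoate | CCOC(=O)CC/C=C/c1ccccc1 | intermediate
4 | (4E)-5-phenylpent-4-en-1-ol | OCCC/C=C/c1ccccc1 | intermediate
5 | 1-phenyl-5-{[(4E)-5-phenylpent-4-en-1-yl]sulfanyl}-1H-tetrazole | C(CC/C=C/c1ccccc1)Sc1nnnn1-c1ccccc1 | intermediate
6 | 1-phenyl-5-{[(4E)-5-phenylpent-4-en-1-yl]sulfinyl}-1H-tetrazole (racemic at sulfur) | O=S(CCC/C=C/c1ccccc1)c1nnnn1-c1ccccc1 | intermediate (not isolated)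
7 | 1-phenyl-5-{[(4E)-5-phenylpent-4-en-1-yl]sulfonyl}-1H-tetrazole | O=S(=O)(CCC/C=C/c1ccccc1)c1nnnn1-c1ccccc1 | intermediate
8 | (R)-citronellal, (3R)-3,7-dimethyloct-6-enal | C[C@H](CCC=C(C)C)CC=O | starting material
9 | (4R)-4,8-dimethylnon-7-en-1-yne | C[C@H](CCC=C(C)C)CC#C | intermediate
10 | 3,3-dimethyl-5-[(3R)-3-methylhex-5-yn-1-yl]-1,2,4-trioxolane (ozonide, mixture at the ring carbon) | C[C@H](CCC1OOC(C)(C)O1)CC#C | intermediate (not isolated)
11 | (4R)-4-methylhept-6-ynal | C[C@H](CCC=O)CC#C | intermediate
12 | potassium salt of the α-sulfonyl carbanion of 7 | [K+].[CH-](CC/C=C/c1ccccc1)S(=O)(=O)c1nnnn1-c1ccccc1 | intermediate (not isolated)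
13 | [(1E,5E,9R)-9-methyldodeca-1,5-dien-11-yn-1-yl]benzene | C[C@H](CC/C=C/CC/C=C/c1ccccc1)CC#C | intermediate
14 | pent-3-yn-1-ol | CC#CCCO | starting material
15 | tert-butyl(dimethyl)(pent-3-yn-1-yloxy)silane | CC#CCCO[Si](C)(C)C(C)(C)C | intermediate
16 | chlorobis(cyclopentadienyl)[(2E)-5-{[tert-butyl(dimethyl)silyl]oxy}pent-2-en-2-yl]zirconium | C/C(=C\CCO[Si](C)(C)C(C)(C)C)[Zr](Cl)(C1C=CC=C1)C1C=CC=C1 | intermediate (not isolated)
17 | tert-butyl{[(3E)-4-iodopent-3-en-1-yl]oxy}dimethylsilane | C/C(I)=C\CCO[Si](C)(C)C(C)(C)C | intermediate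
18 | (3E)-4-iodopent-3-en-1-ol | C/C(I)=C\CCO | intermediate (not isolated)
19 | (3E)-4-iodopent-3-enoic acid | C/C(I)=C\CC(=O)O | intermediate
20 | methyl (3E)-4-iodopent-3-enoate | C/C(I)=C\CC(=O)OC | intermediate
21 | dimethyl[(1E,4R,7E,11E)-2,4-dimethyl-12-phenyldodeca-1,7,11-trien-1-yl]alumane | C[C@H](CC/C=C/CC/C=C/c1ccccc1)C/C(C)=C/[Al](C)C | intermediate (not isolated)
22 | methyl (3E,5E,8R,11E,15E)-4,6,8-trimethyl-16-phenylhexadeca-3,5,11,15-tetraenoate | C[C@H](CC/C=C/CC/C=C/c1ccccc1)C/C(C)=C/C(C)=C/CC(=O)OC | intermediate
23 | methyl 2-[(3S,6R)-4,6-dimethyl-6-[(2R,5E,9E)-2-methyl-10-phenyldeca-5,9-dien-1-yl]-3,6-dihydro-1,2-dioxin-3-yl]acetate | C[C@H](CC/C=C/CC/C=C/c1ccccc1)C[C@]1(C)C=C(C)[C@H](CC(=O)OC)OO1 | intermediate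
24 | 2-[(3S,6R)-4,6-dimethyl-6-[(2R,5E,9E)-2-methyl-10-phenyldeca-5,9-dien-1-yl]-3,6-dihydro-1,2-dioxin-3-yl]acetic acid | C[C@H](CC/C=C/CC/C=C/c1ccccc1)C[C@]1(C)C=C(C)[C@H](CC(=O)O)OO1 | intermediate (precursor of the key step)
25 | (3R,4S,4aR,7aS)-4-iodo-3,4a-dimethyl-3-[(2R,5E,9E)-2-methyl-10-phenyldeca-5,9-dien-1-yl]-4,4a,7,7a-tetrahydro-3H-furo[3,2-c][1,2]dioxin-6-one | C[C@H](CC/C=C/CC/C=C/c1ccccc1)C[C@]1(C)[C@@H](I)[C@]2(C)OC(=O)C[C@@H]2OO1 | intermediate (product of the key step)
26 | (3R,4aS,7aS)-3,4a-dimethyl-3-[(2R,5E,9E)-2-methyl-10-phenyldeca-5,9-dien-1-yl]-4,4a,7,7a-tetrahydro-3H-furo[3,2-c][1,2]dioxin-6-one | C[C@H](CC/C=C/CC/C=C/c1ccccc1)C[C@]1(C)C[C@]2(C)OC(=O)C[C@@H]2OO1 | target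

**Step count**

Total: 16 steps. Longest linear sequence: 10 steps (from 1 through steps 1–4, 7 and 12–16).

**Steps most likely to fail**

Step 13. Ene hydroperoxidation at the two trisubstituted alkenes of the diene (and, more slowly, at C11=C12) may run alongside the cycloaddition. A slow cycloaddition also means long irradiation, during which the excited sensitiser can cleave the O–O bond of the dioxine already formed. Fallback: setting out from 22, singlet oxygen would be delivered thermally and in the dark from a stoichiometric carrier. 1,4-Dimethylnaphthalene would be photooxygenated on its own (O2, methylene blue, CH2Cl2, −40 °C, visible light) to 1,4-dimethyl-1,4-dihydro-1,4-epidioxynaphthalene F1. F1 would then be added in portions to 22 (CH2Cl2, 0 to 25 °C), where it releases singlet oxygen by cycloreversion. This keeps light and sensitiser away from the substrate and allows the reaction to be stopped at partial conversion with recovery of 22, but it does not change the intrinsic cycloaddition-to-ene partition. It comes back to the route at 23, again formed together with its (3R,6S) epimer.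

Step 14. The hydrolase may discriminate poorly between the two ring configurations or prefer the wrong ester, so that the acid is formed with low diastereomeric purity. Fallback: setting out from 23 as the mixture with its (3R,6S) epimer, the two esters would be separated physically by preparative HPLC on a cellulose tris(3,5-dimethylphenylcarbamate) phase, which suits a pair that differs mainly in ring configuration. Ester 23 alone would then be hydrolysed at neutral pH by an esterase chosen for activity only (pig liver esterase, phosphate buffer pH 7/DMSO 9:1, 25 °C), coming back at 24. The assignment of the two esters would be secured by carrying each to the bicyclic lactone and comparing with the natural product.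

Step 12. Methylalumination may be incomplete or not fully regioselective, the aluminium or zinc alkenyl species may attack the ester of 20, or the C3=C4 double bond may migrate into conjugation during the coupling. Fallback: setting out from 13, the alane 21 would be quenched with I2 to give [(1E,5E,9R,11E)-12-iodo-9,11-dimethyldodeca-1,5,11-trien-1-yl]benzene F2, which can be purified free of regioisomer. Separately, 20 would be stannylated (Me6Sn2, Pd(PPh3)4, toluene, 80 °C) to methyl (3E)-4-(trimethylstannyl)pent-3-enoate F3. Stille coupling of F2 with F3 (Pd(PPh3)4, CuCl, LiCl, DMSO, rt to 45 °C) would come back to the route at 22.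

Further compounds
F1 | step 13 | 1,4-dimethyl-1,4-dihydro-1,4-epidioxynaphthalene (meso) | C[C@]12C=C[C@](C)(OO1)c1ccccc12
F0 | step 14 | none | none
F2 | step 12 | [(1E,5E,9R,11E)-12-iodo-9,11-dimethyldodeca-1,5,11-trien-1-yl]benzene | C[C@H](CC/C=C/CC/C=C/c1ccccc1)C/C(C)=C/I
F3 | step 12 | methyl (3E)-4-(trimethylstannyl)pent-3-enoate | C/C(=C\CC(=O)OC)[Sn](C)(C)C
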